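**Plan**
1. Cuts: (a) the C–C bond between the allylic CH2 at the head of the (E,E)-dimethyldecadienyl chain and the carbinol carbon beside the butenolide; (b) butenolide C3=C4 and its ring O–C(=O) bond; (c) the exocyclic C=C and the ring O–C(=O) bond of the α-alkylidene-γ-butyrolactone; (d) the Cα–CH2 bond of that lactone.
2. Enabling feature: the carbinol carbon with butenolide C4 and C5 (O–CH–C(=X)–CH2–O) is a masked 1,3-dihydroxyacetone, so the carbinol carbon is the α-carbon of a 2,2-dimethyl-1,3-dioxan-5-one azaenolate. Its partner is the primary allylic CH2 of a C(CH3)=CH–CH2 unit, the C1-electrophile/C4-nucleophile polarity of head-to-tail prenyl transfer.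
3. Forward: (2E,6E)-farnesol → C12 aldehyde → Still–Gennari olefination → CBS reduction and lactonisation (alkylidene-lactone ring) → allylic bromide; RAMP-hydrazone alkylation joins it to the dioxanone; hydrazone cleavage, Wittig olefination and acetonide removal close the butenolide ring last.
4. Stereochemistry: carbinol (R) from the RAMP auxiliary (temporary C=N–N link, removed in step 12); lactone C5 (S) from (R)-CBS reduction; both (E)-trisubstituted alkenes from farnesol; (Z)-alkylidene from the Still–Gennari step; butenolide regiochemistry from the (E)-selective Wittig reaction on the temporary dioxane ring (removed in step 14).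

Key step: step 11

Assumption: stereocentres that are destroyed later (the epoxide of step 2, the phosphorus-bearing carbon made in step 5) are carried as racemates, and the C=N geometry of the hydrazones is left undefined because the auxiliary is removed.

**Route**

Step 1
Reactants: 1 (2E,6E)-farnesol
Product: 2 (2E,6E)-farnesyl tert-butyldiphenylsilyl ether
Conditions: TBDPSCl, imidazole, DMF, 0 °C to rt
Reagents that add atoms: tert-butyl(chloro)diphenylsilane, CC(C)(C)[Si](Cl)(c1ccccc1)c1ccccc1
Why: Imidazole-promoted O-silylation of a primary allylic alcohol (silyl ether protection), the TBDPS group being chosen because it survives NBS/H2O, K2CO3/MeOH, periodic acid and KHMDS.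

Step 2
Reactants: 2 (2E,6E)-farnesyl tert-butyldiphenylsilyl ether
Product: 4 racemic 10,11-epoxyfarnesyl tert-butyldiphenylsilyl ether, via bromohydrin 3 (not isolated)
Conditions: NBS, THF/H2O, 0 °C; then K2CO3, MeOH, rt
Reagents that add atoms: water, O (the epoxide oxygen); N-bromosuccinimide, O=C1CCC(=O)N1Br (its bromine is carried only by 3)
Why: Electrophilic bromohydrin formation in aqueous THF is selective for the terminal trisubstituted alkene of farnesyl derivatives (the 2,3-alkene is deactivated by the allylic oxygen), and base then closes the epoxide by intramolecular Williamson displacement; the epoxide stereocentre is cleaved in step 3.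

Step 3
Reactants: 4 racemic 10,11-epoxyfarnesyl tert-butyldiphenylsilyl ether
Product: 5 (4E,8E)-10-[(tert-butyldiphenylsilyl)oxy]-4,8-dimethyldeca-4,8-dienal
Conditions: H5IO6, THF/Et2O, 0 °C
Reagents that add atoms: none
Why: Periodic acid hydrolyses the trisubstituted epoxide to the glycol and cleaves it in the same pot (Malaprade-type glycol cleavage), excising acetone while the two (E)-alkenes and the silyl ether are untouched.

Step 4
Reactants: 6 2-chloro-N-methoxy-N-methylacetamide; 7 2-methylprop-1-enylmagnesium bromide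
Product: 8 1-chloro-4-methylpent-3-en-2-one
Conditions: THF, −20 to 0 °C; then cold 1 M HCl
Reagents that add atoms: none
Why: Weinreb ketone synthesis, in which the magnesium-chelated tetrahedral adduct prevents over-addition and the β,β-disubstituted enone released on acidic work-up is too hindered to add the liberated hydroxylamine.

Step 5
Reactants: 9 methyl 2-[bis(2,2,2-trifluoroethoxy)phosphoryl]acetate; 8 1-chloro-4-methylpent-3-en-2-one
Product: 11 methyl 2-[bis(2,2,2-trifluoroethoxy)phosphoryl]-6-methyl-4-oxohept-5-enoate (racemic), via sodium phosphonate 10 (not isolated)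
Conditions: NaH, THF, 0 °C; then 8, NaI (cat.), 0 °C to rt
Reagents that add atoms: none
Why: SN2 C-alkylation of the stabilised phosphonoacetate carbanion by an α-halo ketone (assisted by in situ Finkelstein exchange), a standard entry to α-substituted Horner–Wadsworth–Emmons reagents; the new stereocentre is racemic and is destroyed in step 6.

Step 6
Reactants: 11 keto phosphonate; 5 (4E,8E)-10-[(tert-butyldiphenylsilyl)oxy]-4,8-dimethyldeca-4,8-dienal
Product: 13 methyl (2Z,6E,10E)-12-[(tert-butyldiphenylsilyl)oxy]-6,10-dimethyl-2-(4-methyl-2-oxopent-3-en-1-yl)dodeca-2,6,10-trienoate, via potassium phosphonate 12 (not isolated)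
Conditions: KHMDS, 18-crown-6, THF, −78 °C; then 5, −78 °C, cold NH4Cl quench
Reagents that add atoms: none
Why: Still–Gennari modification of the Horner–Wadsworth–Emmons olefination, in which the electron-poor bis(trifluoroethyl) phosphonate with a dissociated potassium counter-ion eliminates faster than the adducts equilibrate and so places the aldehyde chain cis to the ester, the geometry required for the (Z)-alkylidene lactone.

Step 7
Reactants: 13 (Z)-keto enoate
Product: 15 (3Z,5S)-3-[(4E,8E)-10-[(tert-butyldiphenylsilyl)oxy]-4,8-dimethyldeca-4,8-dien-1-ylidene]-5-(2-methylprop-1-en-1-yl)dihydrofuran-2(3H)-one, via hydroxy ester 14 (not isolated)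
Conditions: (R)-Me-CBS (0.2 equiv), catecholborane, toluene, −78 °C; then PPTS (cat.), toluene, 40 °C
Reagents that add atoms: none
Why: Corey–Bakshi–Shibata reduction of the enone carbonyl, with the alkenyl group as the large substituent so that the (R)-catalyst should give the (S)-allylic alcohol, followed by mild acid-catalysed 5-exo-trig lactonisation of the γ-hydroxy ester, which does not disturb the (Z)-alkene.

Step 8
Reactants: 15 silyl-protected (Z)-alkylidene lactone
Product: 16 (3Z,5S)-3-[(4E,8E)-10-hydroxy-4,8-dimethyldeca-4,8-dien-1-ylidene]-5-(2-methylprop-1-en-1-yl)dihydrofuran-2(3H)-one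
Conditions: HF·pyridine, pyridine, THF, 0 °C to rt
Reagents that add atoms: none
Why: Fluoride-mediated cleavage of the silyl ether (Si–F bond formation) under pyridine-buffered conditions that leave the lactone, its allylic C–O bond and the alkenes intact.

Step 9
Reactants: 16 allylic alcohol
Product: 17 (3Z,5S)-3-[(4E,8E)-10-bromo-4,8-dimethyldeca-4,8-dien-1-ylidene]-5-(2-methylprop-1-en-1-yl)dihydrofuran-2(3H)-one
Conditions: CBr4, PPh3, CH2Cl2, −20 to 0 °C
Reagents that add atoms: carbon tetrabromide, BrC(Br)(Br)Br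
Why: Appel reaction, in which bromide displaces the alkoxyphosphonium group at the primary allylic carbon by SN2 without allylic transposition, so the (E)-alkene is retained and no acid is generated.

Step 10
Reactants: 18 2,2-dimethyl-1,3-dioxan-5-one; 19 (R)-1-amino-2-(methoxymethyl)pyrrolidine (RAMP)
Product: 20 RAMP hydrazone of 2,2-dimethyl-1,3-dioxan-5-one
Conditions: benzene, reflux, Dean–Stark
Reagents that add atoms: none
Why: Hydrazone formation by condensation of the ketone with the N-amino group of the auxiliary under azeotropic removal of water, the standard entry to SAMP/RAMP hydrazones.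

Step 11
Reactants: 20 RAMP hydrazone of 2,2-dimethyl-1,3-dioxan-5-one; 17 allylic bromide
Product: 22 RAMP hydrazone of (4R)-4-[(2E,6E)-3,7-dimethyl-10-[(3Z,5S)-5-(2-methylprop-1-en-1-yl)-2-oxodihydrofuran-3(2H)-ylidene]deca-2,6-dien-1-yl]-2,2-dimethyl-1,3-dioxan-5-one, via lithium azaenolate 21 (not isolated)
Conditions: t-BuLi (slightly less than 20), THF, −78 °C; then 17, −100 to −78 °C, pH 7 quench
Reagents that add atoms: none
Why: tert-Butyllithium deprotonates 20 to the internally chelated lithium azaenolate 21 (C=C fixed inside the dioxine ring, lithium held by the methoxy oxygen), whose α-carbon displaces bromide from the primary allylic carbon of 17 in an SN2 alkylation that forms the bond between the chain CH2 and the future carbinol carbon. The closest known reaction type is the Enders SAMP/RAMP-hydrazone α-alkylation of 2,2-dimethyl-1,3-dioxan-5-one with allylic halides, which is reported to tolerate ester-bearing halides. No ring is closed in this step; the dioxane ring and the C=N–N link to the pyrrolidine are temporary helpers that fix the azaenolate geometry and are removed in steps 14 and 12. The new stereocentre is controlled by the (R)-methoxymethylpyrrolidine auxiliary: the electrophile can reach only the azaenolate face left open by the chelated auxiliary (metalloretentive SE2′ model), which with RAMP should give the (R)-configuration at C4 of the dioxane, the mirror image of the SAMP outcome, and hence the (R)-carbinol of the target. The step needs C-alkylation in preference to attack on the lactone carbonyl or its alkylidene β-carbon, SN2 rather than SN2′ substitution with retention of the (2E)-alkene, and monoalkylation; these are secured by the high SN2 reactivity of a primary allylic bromide at −100 °C, where ester acylation and conjugate addition to a trisubstituted enoate are slow, by the absence of free tert-butyllithium, and by displacement at an unhindered primary carbon. The polarity copies head-to-tail prenyl transfer, an allylic C1 electrophile being attacked by the nucleophilic C4 of the last isoprene unit, here carried as a masked dihydroxyacetone.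

Step 12
Reactants: 22 alkylated RAMP hydrazone
Product: 23 (4R)-4-[(2E,6E)-3,7-dimethyl-10-[(3Z,5S)-5-(2-methylprop-1-en-1-yl)-2-oxodihydrofuran-3(2H)-ylidene]deca-2,6-dien-1-yl]-2,2-dimethyl-1,3-dioxan-5-one
Conditions: sat. aq. oxalic acid, Et2O, rt
Reagents that add atoms: water, O
Why: Mild two-phase hydrolytic cleavage of the hydrazone with oxalic acid (the established racemisation-free release of ketones from SAMP/RAMP hydrazones), which removes the auxiliary as its water-soluble oxalate while the acetonide, the lactone and the α-stereocentre are preserved.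

Step 13
Reactants: 23 (4R)-dioxanone; 24 methyl (triphenylphosphoranylidene)acetate
Product: 25 methyl (2E)-2-[(4R)-4-[(2E,6E)-3,7-dimethyl-10-[(3Z,5S)-5-(2-methylprop-1-en-1-yl)-2-oxodihydrofuran-3(2H)-ylidene]deca-2,6-dien-1-yl]-2,2-dimethyl-1,3-dioxan-5-ylidene]acetate
Conditions: toluene, rt to 40 °C
Reagents that add atoms: none
Why: Wittig olefination of the activated α,α′-dialkoxy ketone with a stabilised ylide under neutral conditions, which spares the α-stereocentre and should place the ester syn to the unsubstituted ring CH2 (C6) to avoid allylic 1,3-strain with the C4 side chain.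

Step 14
Reactants: 25 (E)-enoate acetonide
Product: 27 (3Z,5S)-3-[(4E,8E,11R)-11-hydroxy-4,8-dimethyl-11-(5-oxo-2,5-dihydrofuran-3-yl)undeca-4,8-dien-1-ylidene]-5-(2-methylprop-1-en-1-yl)dihydrofuran-2(3H)-one, via dihydroxy ester 26 (not isolated)
Conditions: AcOH/THF/H2O (3:1:1), 40 °C
Reagents that add atoms: none
Why: Acid-catalysed hydrolysis of the acetonide frees the diol, and the primary hydroxyl, which lies cis to the ester, closes the butenolide by spontaneous 5-exo-trig lactonisation with loss of methanol, leaving the (R)-carbinol untouched.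

**Compound list**
1 | (2E,6E)-farnesol | CC(C)=CCC/C(C)=C/CC/C(C)=C/CO | starting material
2 | (2E,6E)-farnesyl tert-butyldiphenylsilyl ether | CC(C)=CCC/C(C)=C/CC/C(C)=C/CO[Si](c1ccccc1)(c1ccccc1)C(C)(C)C | intermediate
3 | racemic 10-bromo-11-hydroxy-10,11-dihydrofarnesyl tert-butyldiphenylsilyl ether (bromohydrin) | CC(C)(O)C(Br)CC/C(C)=C/CC/C(C)=C/CO[Si](c1ccccc1)(c1ccccc1)C(C)(C)C | intermediate
4 | racemic 10,11-epoxyfarnesyl tert-butyldiphenylsilyl ether | CC1(C)OC1CC/C(C)=C/CC/C(C)=C/CO[Si](c1ccccc1)(c1ccccc1)C(C)(C)C | intermediate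
5 | (4E,8E)-10-[(tert-butyldiphenylsilyl)oxy]-4,8-dimethyldeca-4,8-dienal | O=CCC/C(C)=C/CC/C(C)=C/CO[Si](c1ccccc1)(c1ccccc1)C(C)(C)C | intermediate
6 | 2-chloro-N-methoxy-N-methylacetamide | CON(C)C(=O)CCl | starting material
7 | 2-methylprop-1-enylmagnesium bromide | CC(C)=C[Mg]Br | starting material
8 | 1-chloro-4-methylpent-3-en-2-one | CC(C)=CC(=O)CCl | intermediate
9 | methyl 2-[bis(2,2,2-trifluoroethoxy)phosphoryl]acetate | COC(=O)CP(=O)(OCC(F)(F)F)OCC(F)(F)F | starting material
10 | sodium salt of 9 (phosphonate carbanion) | COC(=O)[CH-]P(=O)(OCC(F)(F)F)OCC(F)(F)F.[Na+] | intermediate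
11 | methyl 2-[bis(2,2,2-trifluoroethoxy)phosphoryl]-6-methyl-4-oxohept-5-enoate (racemic) | COC(=O)C(CC(=O)C=C(C)C)P(=O)(OCC(F)(F)F)OCC(F)(F)F | intermediate
12 | potassium salt of 11 (phosphonate carbanion) | COC(=O)[C-](CC(=O)C=C(C)C)P(=O)(OCC(F)(F)F)OCC(F)(F)F.[K+] | intermediate
13 | methyl (2Z,6E,10E)-12-[(tert-butyldiphenylsilyl)oxy]-6,10-dimethyl-2-(4-methyl-2-oxopent-3-en-1-yl)dodeca-2,6,10-trienoate | CC(C)=CC(=O)C/C(=C/CC/C(C)=C/CC/C(C)=C/CO[Si](c1ccccc1)(c1ccccc1)C(C)(C)C)C(=O)OC | intermediate
14 | methyl (2Z,6E,10E)-12-[(tert-butyldiphenylsilyl)oxy]-2-[(2S)-2-hydroxy-4-methylpent-3-en-1-yl]-6,10-dimethyldodeca-2,6,10-trienoate | CC(C)=C[C@@H](O)C/C(=C/CC/C(C)=C/CC/C(C)=C/CO[Si](c1ccccc1)(c1ccccc1)C(C)(C)C)C(=O)OC | intermediate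
15 | (3Z,5S)-3-[(4E,8E)-10-[(tert-butyldiphenylsilyl)oxy]-4,8-dimethyldeca-4,8-dien-1-ylidene]-5-(2-methylprop-1-en-1-yl)dihydrofuran-2(3H)-one | CC(C)=C[C@@H]1C/C(=C/CC/C(C)=C/CC/C(C)=C/CO[Si](c2ccccc2)(c2ccccc2)C(C)(C)C)C(=O)O1 | intermediate
16 | (3Z,5S)-3-[(4E,8E)-10-hydroxy-4,8-dimethyldeca-4,8-dien-1-ylidene]-5-(2-methylprop-1-en-1-yl)dihydrofuran-2(3H)-one | CC(C)=C[C@@H]1C/C(=C/CC/C(C)=C/CC/C(C)=C/CO)C(=O)O1 | intermediate
17 | (3Z,5S)-3-[(4E,8E)-10-bromo-4,8-dimethyldeca-4,8-dien-1-ylidene]-5-(2-methylprop-1-en-1-yl)dihydrofuran-2(3H)-one | CC(C)=C[C@@H]1C/C(=C/CC/C(C)=C/CC/C(C)=C/CBr)C(=O)O1 | intermediate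
18 | 2,2-dimethyl-1,3-dioxan-5-one | CC1(C)OCC(=O)CO1 | starting material
19 | (R)-1-amino-2-(methoxymethyl)pyrrolidine (RAMP) | COC[C@H]1CCCN1N | starting material
20 | RAMP hydrazone of 2,2-dimethyl-1,3-dioxan-5-one | COC[C@H]1CCCN1N=C1COC(C)(C)OC1 | intermediate
21 | lithium azaenolate of 20 | COC[C@H]1CCCN1N([Li])C1=COC(C)(C)OC1 | intermediate
22 | RAMP hydrazone of ketone 23, (4R) at the dioxane, C=N geometry undefined | CC(C)=C[C@@H]1C/C(=C/CC/C(C)=C/CC/C(C)=C/C[C@H]2OC(C)(C)OCC2=NN2CCC[C@@H]2COC)C(=O)O1 | intermediate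
23 | (4R)-4-[(2E,6E)-3,7-dimethyl-10-[(3Z,5S)-5-(2-methylprop-1-en-1-yl)-2-oxodihydrofuran-3(2H)-ylidene]deca-2,6-dien-1-yl]-2,2-dimethyl-1,3-dioxan-5-one | CC(C)=C[C@@H]1C/C(=C/CC/C(C)=C/CC/C(C)=C/C[C@H]2OC(C)(C)OCC2=O)C(=O)O1 | intermediate
24 | methyl (triphenylphosphoranylidene)acetate | COC(=O)C=P(c1ccccc1)(c1ccccc1)c1ccccc1 | starting material
25 | methyl (2E)-2-[(4R)-4-[(2E,6E)-3,7-dimethyl-10-[(3Z,5S)-5-(2-methylprop-1-en-1-yl)-2-oxodihydrofuran-3(2H)-ylidene]deca-2,6-dien-1-yl]-2,2-dimethyl-1,3-dioxan-5-ylidene]acetate | CC(C)=C[C@@H]1C/C(=C/CC/C(C)=C/CC/C(C)=C/C[C@H]2OC(C)(C)OC/C2=C\C(=O)OC)C(=O)O1 | intermediate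
26 | methyl (2E,4R,6E,10E)-4-hydroxy-3-(hydroxymethyl)-7,11-dimethyl-14-[(3Z,5S)-5-(2-methylprop-1-en-1-yl)-2-oxodihydrofuran-3(2H)-ylidene]tetradeca-2,6,10-trienoate | CC(C)=C[C@@H]1C/C(=C/CC/C(C)=C/CC/C(C)=C/C[C@@H](O)/C(CO)=C/C(=O)OC)C(=O)O1 | intermediate
27 | (3Z,5S)-3-[(4E,8E,11R)-11-hydroxy-4,8-dimethyl-11-(5-oxo-2,5-dihydrofuran-3-yl)undeca-4,8-dien-1-ylidene]-5-(2-methylprop-1-en-1-yl)dihydrofuran-2(3H)-one | CC(C)=C[C@@H]1C/C(=C/CC/C(C)=C/CC/C(C)=C/C[C@@H](O)C2=CC(=O)OC2)C(=O)O1 | target

**Totals**
Total step count: 14. Longest linear sequence: 11 steps (1, 2, 3, 6, 7, 8, 9, 11, 12, 13, 14).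

**Steps most likely to fail**

Step 11. The lithium azaenolate may be consumed by acylation or conjugate addition at the alkylidene lactone, or by proton transfer from its γ-CH2, in competition with the SN2 alkylation. The fallback builds the lactone after the union. It sets out from hydrazone 20 (as its azaenolate 21) and comes back at 25. Azaenolate 21 is alkylated under the same conditions with commercial, ester-free (2E,6E)-farnesyl bromide (CC(C)=CCC/C(C)=C/CC/C(C)=C/CBr) to give the farnesylated RAMP hydrazone F1. Oxalic acid cleavage gives the (4R)-farnesyl dioxanone F2, and Wittig olefination with 24 gives the (E)-enoate F3. Terminal-selective NBS/H2O bromohydrin formation (bromohydrin F4, not isolated) and K2CO3/MeOH give the terminal epoxide F5, which periodic acid cleaves to the aldehyde F6. Still–Gennari olefination of F6 with 12 gives the (Z)-keto enoate F7. (R)-CBS reduction to the hydroxy ester F8 (not isolated) and PPTS lactonisation then deliver 25.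

Step 13. Geometric control in the olefination of the unsymmetrical dioxanone may be incomplete (an ester placed syn to C4 would lactonise onto the secondary hydroxyl), or the centre α to the ketone may epimerise. The fallback fixes the regiochemistry by which hydroxyl is acylated. It sets out from 23 and comes back at 27. Acetonide hydrolysis (AcOH/THF/H2O) gives the dihydroxy ketone F9. Selective esterification of its primary hydroxyl with diethylphosphonoacetic acid (OC(=O)CP(=O)(OCC)OCC; DCC, cat. DMAP, 0 °C) gives the phosphonoacetate F10. An intramolecular Horner–Wadsworth–Emmons reaction under Masamune–Roush conditions (LiCl, i-Pr2NEt, MeCN) then closes the butenolide directly to 27.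

Step 6. Kinetic Z-control may be lost in the olefination, or base may move the skipped enone double bond into conjugation. The fallback uses aldol addition and anti-elimination on a preformed chiral lactone. It sets out from 5 and comes back at 15. Commercial (S)-5-(hydroxymethyl)dihydrofuran-2(3H)-one (OC[C@@H]1CCC(=O)O1) is oxidised (Dess–Martin periodinane) to (S)-5-oxotetrahydrofuran-2-carbaldehyde F11. Wittig olefination with isopropylidenetriphenylphosphorane (from isopropyltriphenylphosphonium iodide and n-BuLi) gives (S)-5-(2-methylprop-1-en-1-yl)dihydrofuran-2(3H)-one F12. Its lithium enolate (LDA, −78 °C) should add to 5 trans to the C5 substituent through a Zimmerman–Traxler transition state of the ring-fixed (E)-enolate to give the anti-aldol F13. Mesylation (MsCl, Et3N) gives the mesylate F14, whose stereospecific anti E2 elimination (DBU, 0 °C, short contact) places the chain cis to the carbonyl and gives 15.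

**Further compounds**
F1 | step 11 | RAMP hydrazone of (4R)-2,2-dimethyl-4-[(2E,6E)-3,7,11-trimethyldodeca-2,6,10-trien-1-yl]-1,3-dioxan-5-one | CC(C)=CCC/C(C)=C/CC/C(C)=C/C[C@H]1OC(C)(C)OCC1=NN1CCC[C@@H]1COC
F2 | step 11 | (4R)-2,2-dimethyl-4-[(2E,6E)-3,7,11-trimethyldodeca-2,6,10-trien-1-yl]-1,3-dioxan-5-one | CC(C)=CCC/C(C)=C/CC/C(C)=C/C[C@H]1OC(C)(C)OCC1=O
F3 | step 11 | methyl (2E)-2-[(4R)-2,2-dimethyl-4-[(2E,6E)-3,7,11-trimethyldodeca-2,6,10-trien-1-yl]-1,3-dioxan-5-ylidene]acetate | CC(C)=CCC/C(C)=C/CC/C(C)=C/C[C@H]1OC(C)(C)OC/C1=C\C(=O)OC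
F4 | step 11 | terminal bromohydrin of F3 (10-bromo-11-hydroxy, racemic at the new centres) | CC(C)(O)C(Br)CC/C(C)=C/CC/C(C)=C/C[C@H]1OC(C)(C)OC/C1=C\C(=O)OC
F5 | step 11 | terminal (10,11) epoxide of F3 | CC1(C)OC1CC/C(C)=C/CC/C(C)=C/C[C@H]1OC(C)(C)OC/C1=C\C(=O)OC
F6 | step 11 | methyl (2E)-2-[(4R)-4-[(2E,6E)-3,7-dimethyl-10-oxodeca-2,6-dien-1-yl]-2,2-dimethyl-1,3-dioxan-5-ylidene]acetate | O=CCC/C(C)=C/CC/C(C)=C/C[C@H]1OC(C)(C)OC/C1=C\C(=O)OC
F7 | step 11 | (Z)-keto enoate from F6 and 12 | CC(C)=CC(=O)C/C(=C/CC/C(C)=C/CC/C(C)=C/C[C@H]1OC(C)(C)OC/C1=C\C(=O)OC)C(=O)OC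
F8 | step 11 | (S)-hydroxy ester from CBS reduction of F7 | CC(C)=C[C@@H](O)C/C(=C/CC/C(C)=C/CC/C(C)=C/C[C@H]1OC(C)(C)OC/C1=C\C(=O)OC)C(=O)OC
F9 | step 13 | (3R)-1,3-dihydroxy ketone from acetonide hydrolysis of 23 | CC(C)=C[C@@H]1C/C(=C/CC/C(C)=C/CC/C(C)=C/C[C@@H](O)C(=O)CO)C(=O)O1
F10 | step 13 | primary (diethoxyphosphoryl)acetate of F9 | CC(C)=C[C@@H]1C/C(=C/CC/C(C)=C/CC/C(C)=C/C[C@@H](O)C(=O)COC(=O)CP(=O)(OCC)OCC)C(=O)O1
F11 | step 6 | (S)-5-oxotetrahydrofuran-2-carbaldehyde | O=C[C@@H]1CCC(=O)O1
F12 | step 6 | (S)-5-(2-methylprop-1-en-1-yl)dihydrofuran-2(3H)-one | CC(C)=C[C@@H]1CCC(=O)O1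
F13 | step 6 | (3S,5S)-3-[(1S)-1-hydroxyalkyl] anti-aldol of F12 with 5 | CC(C)=C[C@@H]1C[C@@H]([C@@H](O)CC/C(C)=C/CC/C(C)=C/CO[Si](c2ccccc2)(c2ccccc2)C(C)(C)C)C(=O)O1
F14 | step 6 | methanesulfonate of F13 | CC(C)=C[C@@H]1C[C@@H]([C@@H](OS(C)(=O)=O)CC/C(C)=C/CC/C(C)=C/CO[Si](c2ccccc2)(c2ccccc2)C(C)(C)C)C(=O)O1
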